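**Retrosynthetic overview**

1. Target 27 ← acetylation and fluoride deprotection ← C4 quaternary centre by conjugate reduction–methylation of a Δ3-enoate, itself from carbonylation of a C4 vinyl iodide; the diene side chain ← C12 aldehyde by two Wittig reactions.
2. 7α-OH with the 8(17)-methylene ← CBS reduction of an α-methylene ketone ← cyclic β-ketophosphonate 16 and formaldehyde.
3. Ring B (formed second) ← one-pot dianionic Carroll rearrangement, 6-exo Michael addition and decarboxylation of the 4-phosphonoacetoacetate 13; C5–C6 and C8–C9 are made in this one operation.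
4. Enabling feature: in ring A, C5 is the allylic terminus of the C3–C4–C5 triad, and in ring B the oxygenated C7 sits between C6 and C8. An acetoacetate hung on a temporary 3β-oxygen can therefore pass C6 to C5 suprafacially, and C8 (marked by the exocyclic C8=C17 methylene as a former carbanion) can then close onto C9 of an acrylate arm on the quaternary C10.
5. Ring A (formed first) ← catalytic asymmetric Diels–Alder reaction of methacrolein with an aminosiloxydiene (sets C10), then olefination, α-iodination and CBS reduction (sets the temporary C3 carbinol).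

Key step: step 7

Remark: positions carry labdane numbering (ring A C1–C5 and C10, ring B C5–C10, C17 exocyclic methylene, C19 carboxyl); the target is read as the 7α-acetoxy, 4β-carboxy, 5α-H, 9α-H, 10β-methyl isomer, the sense of induction of the chromium–salen catalyst is to be established on the first run, and the CBS catalysts are assumed to induce in the sense of their usual models (otherwise the mirror-image catalyst is used).

**Step 1**
Reactants: 1 methacrolein; 2 (E)-1-(dimethylamino)-3-(tert-butyldimethylsilyloxy)buta-1,3-diene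
Product: 3 (1S,2R)-4-(tert-butyldimethylsilyloxy)-2-(dimethylamino)-1-methylcyclohex-3-ene-1-carbaldehyde
Conditions: chiral (salen)CrSbF6 5 mol% (the enantiomer that gives the (1S,2R)-adduct; trivalent chromium; salen = N,N′-bis(3,5-di-tert-butylsalicylidene)-trans-cyclohexane-1,2-diamine dianion), 4 Å MS, CH2Cl2, −40 °C
Reagents that add atoms: none
Why: The electron-rich aminosiloxydiene should add to the α-substituted enal in a Lewis acid-catalysed, endo-selective Diels–Alder reaction, the chiral chromium–salen complex shielding one enal face so that the quaternary carbon (future C10) forms in the configuration shown.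

**Step 2**
Reactants: 3
Product: 6 ethyl (2E)-3-[(1S)-1-methyl-4-oxocyclohex-2-en-1-yl]prop-2-enoate, via silyl enol ether acrylate 4 (not isolated), via amino ketone 5 (not isolated)
Conditions: NaH, (EtO)2P(O)CH2CO2Et, THF, 0 °C; then 48% aq. HF, MeCN, 0 °C to rt
Reagents that add atoms: triethyl phosphonoacetate CCOC(=O)CP(=O)(OCC)OCC
Why: Horner–Wadsworth–Emmons olefination of the non-enolisable aldehyde should give the (E)-acrylate, and HF then hydrolyses the silyl enol ether and triggers β-elimination of dimethylamine to the 4,4-disubstituted cyclohexenone without touching the quaternary centre.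

**Step 3**
Reactants: 6
Product: 7 ethyl (2E)-3-[(1R)-3-iodo-1-methyl-4-oxocyclohex-2-en-1-yl]prop-2-enoate
Conditions: I2, pyridine, CH2Cl2, 0 °C to rt
Reagents that add atoms: iodine II
Why: Pyridine-mediated α-iodination of the enone (Baylis–Hillman-type addition, iodination, elimination) is well precedented for 4,4-disubstituted cyclohexenones and should leave the less electrophilic acrylate alone; the iodide is the latent C19 carboxyl.

**Step 4**
Reactants: 7
Product: 8 ethyl (2E)-3-[(1R,4S)-4-hydroxy-3-iodo-1-methylcyclohex-2-en-1-yl]prop-2-enoate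
Conditions: (R)-2-methyl-CBS-oxazaborolidine (20 mol%), catecholborane, toluene, −78 °C
Reagents that add atoms: none
Why: Corey–Bakshi–Shibata reduction of α-iodoenones is strongly face-selective with the iodovinyl carbon as the large group, so the catalyst should override the remote quaternary centre and give the carbinol (future C3) with OH cis to the ring methyl.

**Step 5**
Reactants: 9 (diethoxyphosphoryl)acetic acid; 10 2,2-dimethyl-1,3-dioxane-4,6-dione
Product: 11 5-[2-(diethoxyphosphoryl)-1-hydroxyethylidene]-2,2-dimethyl-1,3-dioxane-4,6-dione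
Conditions: DCC, DMAP, CH2Cl2, 0 °C to rt
Reagents that add atoms: none
Why: Carbodiimide-mediated C-acylation of the dioxanedione by a carboxylic acid is the standard route to acyl derivatives that serve as acylketene precursors.

**Step 6**
Reactants: 8; 11
Product: 13 (1S,4R)-4-[(E)-3-ethoxy-3-oxoprop-1-enyl]-2-iodo-4-methylcyclohex-2-en-1-yl 4-(diethoxyphosphoryl)-3-oxobutanoate, via acylketene 12 (not isolated)
Conditions: toluene, 80 °C
Reagents that add atoms: none
Why: Thermolysis of the acylated dioxanedione releases acetone and CO2 to give an acylketene that the secondary allylic alcohol traps with retention at the carbinol, a standard β-keto ester synthesis run well below the temperature of a neutral Carroll rearrangement.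

**Step 7**
Reactants: 13
Product: 16 bicyclic β-ketophosphonate (trans-fused Δ3-octalin with 4-iodo, 7-oxo, 8-diethoxyphosphoryl as C8 epimers, 9β-CH2CO2Et, 5α-H, 9α-H, 10β-CH3), via rearranged keto acid 14 (not isolated), via bicyclic keto acid 15 (not isolated)
Conditions: LiN(SiMe3)2 (2.2 equiv), THF, −78 to 65 °C; 1 M HCl; toluene, 80 °C
Reagents that add atoms: none
Why: Double deprotonation gives the C6/C8 bis-enolate, whose ester-enolate half undergoes a [3,3] shift across the C3–C4–C5 allyl unit (dianionic Carroll rearrangement, an ester-enolate Claisen), forming C5–C6 and moving the alkene to C3=C4(I); the phosphonate-stabilised C8 carbanion that survives then adds to C9 of the acrylate arm, and acidification with warming decarboxylates the β-keto acid. The closest known reaction types are the dianion Carroll rearrangement of cyclohexenyl acetoacetates and the intramolecular Michael addition of β-ketophosphonate anions to enoates. Ring B is the only ring closed, by a 6-exo-trig conjugate addition between the trans-disposed arms on C5 and C10, which can only give the trans-fused decalin. C5 is set by suprafacial transfer of chirality from the 3β-oxygen (new bond cis to the C10 methyl, hence 5α-H); C9 should be set in a chair-like, reversible closure that places CH2CO2Et equatorial (9α-H); C8 is epimerisable and is lost in step 8. Regiochemistry is fixed by the tether, since only the acetoacetate α-carbon (C6) lies in the six-atom array and only C8 keeps carbanion character afterwards. Chemoselectivity is secured by the C4 iodide, which, unlike an ester there, offers no second Michael acceptor in ring A, and the temporary C3 oxygen and its ester carbon leave as CO2.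

**Step 8**
Reactants: 16
Product: 17 α-methylene ketone (trans-fused Δ3-octalin with 4-iodo, 7-oxo, 8-methylene, 9β-CH2CO2Et, 5α-H, 9α-H, 10β-CH3)
Conditions: 37% aq. CH2O, K2CO3, THF, rt
Reagents that add atoms: formaldehyde C=O
Why: Horner–Wadsworth–Emmons reaction of the cyclic β-ketophosphonate anion with formaldehyde is the classical regiospecific route to α-methylene ketones, so C17 should be placed on C8 only.

**Step 9**
Reactants: 17
Product: 18 7α-alcohol (as 17 with axial 7α-OH in place of the ketone)
Conditions: (S)-2-methyl-CBS-oxazaborolidine (30 mol%), catecholborane, toluene, −78 °C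
Reagents that add atoms: none
Why: Corey–Bakshi–Shibata 1,2-reduction of the enone, with the methylene-bearing carbon as the large group, should deliver hydride to the β face of C7 under catalyst control and give the axial 7α-alcohol without conjugate reduction.

**Step 10**
Reactants: 18
Product: 19 7α-tert-butyldimethylsilyl ether of 18
Conditions: TBSOTf, 2,6-lutidine, CH2Cl2, −78 to 0 °C
Reagents that add atoms: tert-butyldimethylsilyl trifluoromethanesulfonate CC(C)(C)[Si](C)(C)OS(=O)(=O)C(F)(F)F
Why: Silylation of the hindered axial allylic alcohol with the silyl triflate protects it through the hydride, ylide and enolate steps and allows its later removal together with the ester protecting group.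

**Step 11**
Reactants: 19
Product: 20 C12 aldehyde (as 19 with 9β-CH2CHO)
Conditions: i-Bu2AlH (1.1 equiv), CH2Cl2, −78 °C
Reagents that add atoms: none
Why: Low-temperature i-Bu2AlH reduction of the only ester in the molecule should stop at the tetrahedral aluminate and give the aldehyde on work-up, the vinyl iodide, silyl ether and alkenes being inert.

**Step 12**
Reactants: 20
Product: 21 (E)-α-methyl enal (side chain CH2-CH=C(CH3)-CHO on C9)
Conditions: Ph3P=C(CH3)CHO, toluene, 90 °C
Reagents that add atoms: 2-(triphenylphosphoranylidene)propanal CC(C=O)=P(c1ccccc1)(c1ccccc1)c1ccccc1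
Why: Wittig reaction with the stabilised α-methyl formyl ylide is reliably (E)-selective and builds the trisubstituted C12=C13 alkene of the side chain.

**Step 13**
Reactants: 21
Product: 22 diene vinyl iodide (side chain CH2-CH=C(CH3)-CH=CH2, 12E)
Conditions: Ph3PCH3Br, KOt-Bu, THF, 0 °C
Reagents that add atoms: methyltriphenylphosphonium bromide C[P+](c1ccccc1)(c1ccccc1)c1ccccc1.[Br-]
Why: Wittig methylenation of the enal completes the (E)-1,3-diene, and the non-stabilised ylide does not attack the vinyl iodide or the silyl ether.

**Step 14**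
Reactants: 22
Product: 23 2-(trimethylsilyl)ethyl Δ3-enoate (as 22 with C4-CO2CH2CH2SiMe3 in place of iodine)
Conditions: Pd(OAc)2 (5 mol%), dppf, CO (1 atm), Me3SiCH2CH2OH, Et3N, DMF, 60 °C
Reagents that add atoms: carbon monoxide [C-]#[O+]; 2-(trimethylsilyl)ethanol C[Si](C)(C)CCO
Why: Palladium-catalysed alkoxycarbonylation of the vinyl iodide (oxidative addition, CO insertion, alcoholysis) installs C19 as a fluoride-labile ester and creates the Δ3-enoate, the diene being a spectator under CO.

**Step 15**
Reactants: 23
Product: 25 C4-quaternary ester (4α-CH3, 4β-CO2CH2CH2SiMe3, ring A saturated), via lithium ester enolate 24 (not isolated)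
Conditions: LiBH(s-Bu)3, THF, −78 °C; then MeI, −78 to −20 °C
Reagents that add atoms: iodomethane CI
Why: Conjugate hydride addition to C3 of the enoate generates the C4 ester enolate regiospecifically (reductive alkylation), and iodomethane should then approach from the equatorial α face, away from the axial C10 methyl, giving 4α-CH3 and the axial 4β-ester.

**Step 16**
Reactants: 25
Product: 26 7α-hydroxy-labda-8(17),12E,14-trien-19-oic acid
Conditions: Bu4NF (4 equiv), THF, rt; then 1 M HCl work-up
Reagents that add atoms: none
Why: Fluoride cleaves the secondary silyl ether and, by attack at silicon with β-elimination of ethylene, the 2-(trimethylsilyl)ethyl ester of the hindered acid, under conditions that leave the diene and the exocyclic alkene untouched.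

**Step 17**
Reactants: 26
Product: 27 7α-acetoxy-labda-8(17),12E,14-trien-19-oic acid (target)
Conditions: Ac2O, pyridine, DMAP (cat.), CH2Cl2, rt; aqueous work-up
Reagents that add atoms: acetic anhydride CC(=O)OC(C)=O
Why: DMAP-catalysed acetylation of the axial allylic alcohol should give the 7α-acetate with retention, and the hindered tertiary acid is recovered free after aqueous work-up.

**Compound list**

1 | methacrolein (2-methylprop-2-enal) | CC(=C)C=O | starting material
2 | (E)-1-(dimethylamino)-3-(tert-butyldimethylsilyloxy)buta-1,3-diene | CN(C)/C=C/C(=C)O[Si](C)(C)C(C)(C)C | starting material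
3 | (1S,2R)-4-(tert-butyldimethylsilyloxy)-2-(dimethylamino)-1-methylcyclohex-3-ene-1-carbaldehyde (NMe2 cis to CHO) | CN(C)[C@@H]1C=C(O[Si](C)(C)C(C)(C)C)CC[C@]1(C)C=O | intermediate
4 | silyl enol ether acrylate (3 with CHO replaced by (E)-CH=CH-CO2Et) | CN(C)[C@@H]1C=C(O[Si](C)(C)C(C)(C)C)CC[C@]1(C)/C=C/C(=O)OCC | intermediate
5 | amino ketone (4 with the silyl enol ether hydrolysed to the ketone) | CN(C)[C@@H]1CC(=O)CC[C@]1(C)/C=C/C(=O)OCC | intermediate
6 | ethyl (2E)-3-[(1S)-1-methyl-4-oxocyclohex-2-en-1-yl]prop-2-enoate | CCOC(=O)/C=C/[C@]1(C)C=CC(=O)CC1 | intermediate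
7 | ethyl (2E)-3-[(1R)-3-iodo-1-methyl-4-oxocyclohex-2-en-1-yl]prop-2-enoate | CCOC(=O)/C=C/[C@]1(C)C=C(I)C(=O)CC1 | intermediate
8 | ethyl (2E)-3-[(1R,4S)-4-hydroxy-3-iodo-1-methylcyclohex-2-en-1-yl]prop-2-enoate (OH cis to CH3) | CCOC(=O)/C=C/[C@]1(C)C=C(I)[C@@H](O)CC1 | intermediate
9 | (diethoxyphosphoryl)acetic acid | CCOP(=O)(CC(=O)O)OCC | starting material
10 | 2,2-dimethyl-1,3-dioxane-4,6-dione | CC1(C)OC(=O)CC(=O)O1 | starting material
11 | 5-[2-(diethoxyphosphoryl)-1-hydroxyethylidene]-2,2-dimethyl-1,3-dioxane-4,6-dione | CCOP(=O)(OCC)CC(O)=C1C(=O)OC(C)(C)OC1=O | intermediate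
12 | diethyl (2,4-dioxobut-3-en-1-yl)phosphonate (acylketene) | CCOP(=O)(OCC)CC(=O)C=C=O | intermediate
13 | (1S,4R)-4-[(E)-3-ethoxy-3-oxoprop-1-enyl]-2-iodo-4-methylcyclohex-2-en-1-yl 4-(diethoxyphosphoryl)-3-oxobutanoate | CCOC(=O)/C=C/[C@]1(C)C=C(I)[C@@H](OC(=O)CC(=O)CP(=O)(OCC)OCC)CC1 | intermediate
14 | rearranged keto acid (ring alkene at C3=C4(I); C5 carries CH(CO2H)C(=O)CH2P(O)(OEt)2 cis to the C10 methyl) | CCOC(=O)/C=C/[C@@]1(C)CCC=C(I)[C@@H]1C(C(=O)O)C(=O)CP(=O)(OCC)OCC | intermediate
15 | bicyclic keto acid (16 with CO2H still on C6) | CCOC(=O)C[C@@H]1[C@@]2(C)CCC=C(I)[C@@H]2C(C(=O)O)C(=O)C1P(=O)(OCC)OCC | intermediate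
16 | bicyclic β-ketophosphonate (trans-fused Δ3-octalin; 4-iodo, 7-oxo, 8-P(O)(OEt)2 as C8 epimers, 9β-CH2CO2Et, 5α-H, 9α-H, 10β-CH3) | CCOC(=O)C[C@@H]1[C@@]2(C)CCC=C(I)[C@@H]2CC(=O)C1P(=O)(OCC)OCC | intermediate
17 | α-methylene ketone (16 with C8=CH2 in place of the phosphonate) | CCOC(=O)C[C@@H]1[C@@]2(C)CCC=C(I)[C@@H]2CC(=O)C1=C | intermediate
18 | 7α-alcohol (axial OH) | CCOC(=O)C[C@@H]1[C@@]2(C)CCC=C(I)[C@@H]2C[C@@H](O)C1=C | intermediate
19 | 7α-TBS ether | CCOC(=O)C[C@@H]1[C@@]2(C)CCC=C(I)[C@@H]2C[C@@H](O[Si](C)(C)C(C)(C)C)C1=C | intermediate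
20 | C12 aldehyde | O=CC[C@@H]1[C@@]2(C)CCC=C(I)[C@@H]2C[C@@H](O[Si](C)(C)C(C)(C)C)C1=C | intermediate
21 | (E)-α-methyl enal | O=C/C(C)=C/C[C@@H]1[C@@]2(C)CCC=C(I)[C@@H]2C[C@@H](O[Si](C)(C)C(C)(C)C)C1=C | intermediate
22 | diene vinyl iodide (12E) | C=C/C(C)=C/C[C@@H]1[C@@]2(C)CCC=C(I)[C@@H]2C[C@@H](O[Si](C)(C)C(C)(C)C)C1=C | intermediate
23 | 2-(trimethylsilyl)ethyl Δ3-enoate | C=C/C(C)=C/C[C@@H]1[C@@]2(C)CCC=C(C(=O)OCC[Si](C)(C)C)[C@@H]2C[C@@H](O[Si](C)(C)C(C)(C)C)C1=C | intermediate
24 | lithium ester enolate at C4 | C=C/C(C)=C/C[C@@H]1[C@@]2(C)CCCC(=C([O-])OCC[Si](C)(C)C)[C@@H]2C[C@@H](O[Si](C)(C)C(C)(C)C)C1=C.[Li+] | intermediate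
25 | C4-quaternary ester (4α-CH3, 4β-CO2CH2CH2SiMe3, 7α-OTBS) | C=C/C(C)=C/C[C@@H]1[C@@]2(C)CCC[C@](C)(C(=O)OCC[Si](C)(C)C)[C@@H]2C[C@@H](O[Si](C)(C)C(C)(C)C)C1=C | intermediate
26 | 7α-hydroxy-labda-8(17),12E,14-trien-19-oic acid | C=C/C(C)=C/C[C@@H]1[C@@]2(C)CCC[C@](C)(C(=O)O)[C@@H]2C[C@@H](O)C1=C | intermediate
27 | 7α-acetoxy-labda-8(17),12E,14-trien-19-oic acid | C=C/C(C)=C/C[C@H]1C(=C)[C@H](OC(C)=O)C[C@@H]2[C@]1(C)CCC[C@]2(C)C(=O)O | target

**Step count and risks**

Total step count: 17. Longest linear sequence: 16 (steps 1–4 and 6–17; step 5 is a one-step side branch).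

Steps most likely to fail:

- Step 7. The dianion may be consumed by proton transfer or elimination before the sigmatropic shift, or the conjugate addition may stall or close with the wrong C9 configuration. The fallback uncouples the two bond formations with known chemistry: from 13, a neutral thermal Carroll rearrangement in xylene at 140 °C should give, after loss of CO2 from 14, the open-chain β-ketophosphonate F1; LiCl and DBU in MeCN would then close ring B by intramolecular Michael addition under equilibrating conditions and rejoin the route at 16.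
- Step 9. Facial selectivity may be poor if the substrate's preference for axial hydride delivery opposes the catalyst. The fallback accepts the substrate bias and corrects it: from 17, NaBH4 with CeCl3·7H2O in EtOH should give the equatorial 7β-alcohol F2; Mitsunobu inversion with 4-nitrobenzoic acid, PPh3 and diisopropyl azodicarboxylate would give the 7α-(4-nitrobenzoate) F3, and K2CO3 in EtOH would release 18.
- Step 15. Hydride delivery to the trisubstituted enoate may be incomplete or compete with 1,2-reduction, leaving too little enolate for alkylation. The fallback separates reduction from alkylation: from 23, [(Ph3P)CuH]6 (cat.) with PhSiH3 in toluene should give the saturated ester F4 as a C4 epimer mixture; LiN(i-Pr)2 in THF at −78 °C followed by MeI would then methylate the only ester enolate from the α face and rejoin at 25.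

**Further compounds**

F1 | step 7 | open-chain β-ketophosphonate (14 after loss of CO2) | CCOC(=O)/C=C/[C@@]1(C)CCC=C(I)[C@@H]1CC(=O)CP(=O)(OCC)OCC
F2 | step 9 | 7β-alcohol (equatorial epimer of 18) | CCOC(=O)C[C@@H]1[C@@]2(C)CCC=C(I)[C@@H]2C[C@H](O)C1=C
F3 | step 9 | 7α-(4-nitrobenzoate) of 18 | CCOC(=O)C[C@@H]1[C@@]2(C)CCC=C(I)[C@@H]2C[C@@H](OC(=O)c3ccc(cc3)[N+](=O)[O-])C1=C
F4 | step 15 | saturated 2-(trimethylsilyl)ethyl ester (C4-H epimers) | C=C/C(C)=C/C[C@@H]1[C@@]2(C)CCCC(C(=O)OCC[Si](C)(C)C)[C@@H]2C[C@@H](O[Si](C)(C)C(C)(C)C)C1=C
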